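**Main step.** The flask gets a small charge: 2 mol% of free catalyst on 0.50 M of starting material, so [free catalyst] is 10.0 mM at the start. The spring run, with 20.0 mM, reads 15% product at 2.00 h. Scaling that speed to the flask, with the main step alone and no catalyst lost, I reckon 10% conversion after about 2.67 h, and on this view a doubled charge doubles the rate.

| flask | starting material | reagent | free catalyst | remark |
|---|---|---|---|---|
| summer | 0.25 M | 0.95 equiv | 2 mol% | run made earlier |
| spring | 1 M | 0.95 equiv | 2 mol% | run made earlier |
| autumn | 0.50 M | 0.95 equiv | 4 mol% | run made earlier |
| flask | 0.50 M | 0.950 equiv | 2 mol% |  |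

| run | time / h | product / % | starting material / % |
|---|---|---|---|
| summer | 0.667 | 3 | 98 |
| summer | 1.33 | 3 | 98 |
| summer | 3.00 | 4 | 94 |
| summer | 8.00 | 7 | 93 |
| spring | 2.00 | 15 | 84 |
| spring | 4.00 | 20 | 76 |
| spring | 6.00 | 21 | 76 |
| spring | 8.00 | 22 | 76 |
| autumn | 2.00 | 16 | 85 |
| autumn | 4.00 | 19 | 78 |
| autumn | 6.00 | 21 | 78 |
| autumn | 8.00 | 24 | 78 |

(readings scatter by 1.5 percentage points)

- the analysis behind the earlier runs scatters by 1.5 percentage points, standard deviation

- apparent order in reagent when 10% of the starting material are converted (percent change of the rate of making product for one percent more reagent charged)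
- factor on the rate of making product when 10% of the starting material are converted if free catalyst is charged twice over

**Catalyst loss.** But product creeps late: spring reads 20% at 4.00 h and 22% at 8.00 h, and autumn, with 20.0 mM, reads 24% at 8.00 h. I read this as catalyst deactivation, and I carry the capacity, the last product reading per unit of [free catalyst] charged, averaged over these two runs: 11.5 L mol⁻¹. For the flask this gives an end near 11.5%.

**Small difference.** My estimate of the flask's end lies close to 10%, so I compute only the room left there, 1.5 percentage points. If product closes on its end at the same pace in the flask and with a doubled charge, whose end I take as twice as far, the rate goes with this room, and doubling the catalyst gives 8.67. A small shift in the end moves this factor strongly, so the late readings are the ones to watch. The reagent ratio stays at 0.95 equiv in summer, 0.95 equiv in spring and 0.95 equiv in autumn, so these runs do not show its order; I assume 0.5.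

**The forecast.** It says 1 for the order and 8 for the factor, on the view that “10% conversion falls in the dying tail”. Its factor is a little below mine and its order above mine.

**The result.** The flask gives an order of 0.64 and a factor of 5.60.

    starting material + catalyst intermediate A ⇌ catalyst intermediate B (K = 3.90 L mol⁻¹, k = 0.710 L mol⁻¹ min⁻¹)
    reagent + free catalyst ⇌ catalyst intermediate A (K = 1.60 L mol⁻¹, k = 0.910 L mol⁻¹ min⁻¹)
    catalyst intermediate B → free catalyst + product (k = 0.260 min⁻¹)
    catalyst intermediate A → spent catalyst (k = 0.0310 min⁻¹)

At 10.0 h the flask holds 12.5% product, with 99.3% of its catalyst spent. Its capacity is thus 12.5 L mol⁻¹, larger than my 11.5 L mol⁻¹, and the room is 2.5 points, which makes the ratio of rooms 6.00. On the summer run, with 5.00 mM, this capacity gives 6.25% product, and its last reading is 7%.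

The runs stem from a simulated flask from invented constants; noise was put on by code.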